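At early times the north run lost starting material fast, with 18.9% left at 15.0 s, but it levelled off at 4.5% by 60.0 s. So I worked with the fraction left.

- north: starting material 0.13 M; partner 0.52 M; catalyst 0.34 mM; run made earlier
- flask: starting material 0.13 M; partner 0.260 M; catalyst 0.34 mM; time 5.0 min
north run (percent of the starting material charged)

| time / s | target / % | starting material / % |
|---|---|---|
| 15.0 | 75.3 | 18.9 |
| 30.0 | 79.0 | 7.1 |
| 50.0 | 71.9 | 4.9 |
| 60.0 | 67.9 | 4.5 |

(scatter of a reading: 0.3 percentage points)
- the best time, 5.0 min at the latest, for target
- the amount of target, in percent of the starting material charged, at that time

At 60.0 s, counting what north had missing as over-reaction product, 27.6%, partner stood at 0.360 M. Target over starting material times partner then read 41.9 L mol⁻¹, my balance constant, the equilibrium of the reversible step as a reading.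

share left = 1 / (1 + balance constant × partner)

From above: with the flask's partner untouched, the share left was 8.40%, so target stayed under 91.6%. Target that high would cost partner down to 0.141 M, and with at least that much partner balance lay no lower than this:

share left = 14.5%, target at balance = 85.5% at least

That much target left at most 0.149 M of partner, which gave the real limit:

share left = 13.8%, ceiling = 86.2%

From below: the flask's partner began below north's at 60.0 s, so I scaled north's loss to about 19.9% by that time, which put the flask's partner near 0.104 M at the lowest. North's first 15.0 s ran on partner averaging 0.464 M, so the same partner-time took the flask 66.8 s, and I carried north's 18.9% left over to that moment. This ignores the back step, so it is an estimate, not a limit: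

floor = 58.9%

The forecast gave 73% at 1 min, inside my bracket : “Target rises to a broad maximum near 60 s, about 73%, then falls slowly.”

The flask gave 74.3% at 0.944 min, also inside .

    partner → decomposition product (k = 6.18 × 10⁻⁶ s⁻¹)
    partner + target → over-reaction product (k = 0.0172 L mol⁻¹ s⁻¹)
    starting material + partner + catalyst ⇌ target + catalyst, rate k3*[starting material]*[partner]*[catalyst] forward; the back reaction follows from the equilibrium constant (K = 46.6 L mol⁻¹, k = 788 L² mol⁻² s⁻¹)

In the flask, half of the conversion to target up to 5.00 min was done by 0.167 min, but half of the over-reaction by 1.99 min. At 5.00 min, target was made at 0.0508 of the rate it was used up, each step net. With 36.3% of the partner left then, my constant gave a share left of 20.2%, and the flask held 18.7%. The neighbour charged with 0.052 M of starting material kept 69.3% of its partner, so the reckoning gave 11.7%, and it held 11.1%.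

The data stem from a simulated flask with constants of no real substance; the scatter is artificial.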